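The ten-membered carbocycle (C1–C10) is disconnected at C7–C8, the bond between the lactone β-carbon and the C8 carbinol: the exocyclic C11=C13 methylene with C7–C8(O) is the retron of a carbonyl allylation. The key step is an intramolecular chromium(II) Nozaki–Hiyama allylation in which a 3-(bromomethyl)butenolide attacks a tethered aldehyde through C7; in one operation it closes the carbocycle, sets C7 and C8 and unveils the α-methylene lactone. The precursor is an acyclic chain that already carries the butenolide ring (C6 set), the Z-C4=C5 alkene, the C3 acetate, the 1,10-oxirane and a C8 aldehyde; it is assembled from a Z-iodoalkene and a homoallylic aldehyde.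

Key step: step 16

Remark: locants C1–C15 are the germacrane locants of the target (C1–C10 carbocycle, C11–C13 lactone carbons, C14 on C10, C15 on C4); 4-(4-methoxybenzyloxy)but-1-yne (7) is taken as a catalogue compound.

Step 1
Reactants: 1 (E)-but-2-enal; 2 propyne
Product: 3 (2E,4S)-hept-2-en-5-yn-4-ol
Conditions: ProPhenol ligand (antipode directing Re-face addition, 10 mol%), Me2Zn, Ph3P=O (20 mol%), toluene, 0 °C
Reagents that add atoms: none
Why: Zinc–ProPhenol-catalysed enantioselective alkynylation of an enal, in which the dinuclear zinc catalyst should deliver the propynyl group in a 1,2-fashion to the Re face and so set the future C6 as S (it becomes 6R in the lactone only through a change of CIP priorities).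

Step 2
Reactants: 3 (2E,4S)-hept-2-en-5-yn-4-ol
Product: 5 (2E,4S,5Z)-6-iodohepta-2,5-dien-4-ol, via cyclic alkenylaluminate 4 (not isolated)
Conditions: Red-Al, THF, 0 °C to rt; then I2, THF, −78 °C
Reagents that add atoms: iodine, II
Why: Hydroxyl-directed trans-hydroalumination of the propargylic alcohol (hydride to C5, aluminium to C4 in a five-membered oxa-aluminacycle) followed by iodinolysis with retention should give the iodoalkene with iodine cis to C6, the isolated propenyl group being inert.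

Step 3
Reactants: 5 (2E,4S,5Z)-6-iodohepta-2,5-dien-4-ol
Product: 6 triethyl{[(2E,4S,5Z)-6-iodohepta-2,5-dien-4-yl]oxy}silane
Conditions: TESCl, imidazole, CH2Cl2, 0 °C
Reagents that add atoms: chlorotriethylsilane, CC[Si](Cl)(CC)CC
Why: Standard silyl ether formation; O6 must be masked so that C3 can later pass through the ketone level without the Z-γ-hydroxy enone closing to a furan.

Step 4
Reactants: 7 1-[(but-3-yn-1-yloxy)methyl]-4-methoxybenzene; 8 oxirane
Product: 11 (E)-6-[(4-methoxybenzyl)oxy]-4-methylhex-3-en-1-ol, via alkenyldimethylalane 9 (not isolated), via lithium alkenylaluminate 10 (not isolated)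
Conditions: Me3Al, Cp2ZrCl2 (cat.), CH2Cl2, 0 °C to rt; n-BuLi, hexane/THF, −78 °C; then oxirane, −78 °C to rt
Reagents that add atoms: trimethylaluminium, C[Al](C)C
Why: Negishi zirconium-catalysed syn-carboalumination puts the methyl group (C14) on the internal alkyne carbon and aluminium on the terminal one, and the derived aluminate opens oxirane with alkenyl transfer and retention, which fixes the E geometry of C1=C10.

Step 5
Reactants: 11 (E)-6-[(4-methoxybenzyl)oxy]-4-methylhex-3-en-1-ol
Product: 12 (E)-6-[(4-methoxybenzyl)oxy]-4-methylhex-3-enal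
Conditions: Dess–Martin periodinane, NaHCO3, CH2Cl2, 0 °C
Reagents that add atoms: none
Why: Buffered Dess–Martin oxidation should stop at the β,γ-unsaturated aldehyde without moving the double bond into conjugation; the aldehyde is used crude.

Step 6
Reactants: 6 triethyl{[(2E,4S,5Z)-6-iodohepta-2,5-dien-4-yl]oxy}silane; 12 (E)-6-[(4-methoxybenzyl)oxy]-4-methylhex-3-enal
Product: 13 (2E,4S,5Z,9E)-12-[(4-methoxybenzyl)oxy]-6,10-dimethyl-4-[(triethylsilyl)oxy]dodeca-2,5,9-trien-7-ol (C7-epimer mixture; C7 is C3 of the target)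
Conditions: CrCl2, NiCl2 (cat.), DMSO/THF, rt
Reagents that add atoms: none
Why: Nozaki–Hiyama–Kishi coupling: nickel inserts into the C–I bond with retention of the Z geometry and the alkenylchromium adds chemoselectively to the aldehyde, forming C3–C4 with C3 cis to C6; the C3 configuration is corrected in steps 7 and 8.

Step 7
Reactants: 13 C7-epimeric trienol
Product: 14 (2E,4S,5Z,9E)-12-[(4-methoxybenzyl)oxy]-6,10-dimethyl-4-[(triethylsilyl)oxy]dodeca-2,5,9-trien-7-one
Conditions: Dess–Martin periodinane, NaHCO3, CH2Cl2, 0 °C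
Reagents that add atoms: none
Why: Dess–Martin oxidation converges both epimers on one Z-enone under neutral conditions that should leave the Z-alkene and the β,γ-alkene in place.

Step 8
Reactants: 14 Z-enone
Product: 15 (2E,4S,5Z,7S,9E)-12-[(4-methoxybenzyl)oxy]-6,10-dimethyl-4-[(triethylsilyl)oxy]dodeca-2,5,9-trien-7-ol
Conditions: (R)-2-methyl-CBS-oxazaborolidine, catecholborane, toluene, −78 °C
Reagents that add atoms: none
Why: Corey–Bakshi–Shibata reduction in which the α-methylalkenyl group is the large substituent and the CH2 group the small one, so the (R)-catalyst should give the 3S alcohol by 1,2-reduction; catecholborane does not hydroborate the alkenes at this temperature.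

Step 9
Reactants: 15 (7S)-trienol
Product: 16 (2E,4S,5Z,7S,9E)-12-[(4-methoxybenzyl)oxy]-6,10-dimethyl-4-[(triethylsilyl)oxy]dodeca-2,5,9-trien-7-yl acetate
Conditions: Ac2O, pyridine, DMAP (cat.), CH2Cl2, 0 °C to rt
Reagents that add atoms: acetic anhydride, CC(=O)OC(C)=O
Why: DMAP-catalysed acetylation installs the C3 acetate of the target with retention.

Step 10
Reactants: 16 trienyl acetate
Product: 17 (2E,4S,5Z,7S)-8-[(2R,3R)-3-{2-[(4-methoxybenzyl)oxy]ethyl}-3-methyloxiran-2-yl]-6-methyl-4-[(triethylsilyl)oxy]octa-2,5-dien-7-yl acetate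
Conditions: D-fructose-derived Shi ketone (30 mol%), Oxone, K2CO3, Bu4NHSO4, MeCN/dimethoxymethane/aq. borate buffer, 0 °C
Reagents that add atoms: Oxone (potassium peroxymonosulfate), [K+].[O-]S(=O)(=O)OO
Why: Shi asymmetric epoxidation through a spiro transition state should give the (1R,10R) trans-epoxide from the E-alkene under reagent control, and it should select the isolated C1=C10 alkene because C4=C5 and the propenyl group are deactivated by their allylic oxygens.

Step 11
Reactants: 17 epoxy silyl ether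
Product: 18 (2E,4S,5Z,7S)-4-hydroxy-8-[(2R,3R)-3-{2-[(4-methoxybenzyl)oxy]ethyl}-3-methyloxiran-2-yl]-6-methylocta-2,5-dien-7-yl acetate
Conditions: HF·pyridine, pyridine, THF, 0 °C
Reagents that add atoms: none
Why: Buffered fluoride desilylation removes the secondary triethylsilyl ether; the medium is neither strongly acidic nor basic, so the trisubstituted epoxide, the PMB ether and the acetate (no migration to O6) should survive.

Step 12
Reactants: 18 C6 alcohol; 19 2-(bromomethyl)prop-2-enoic acid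
Product: 20 (2E,4S,5Z,7S)-7-acetoxy-8-[(2R,3R)-3-{2-[(4-methoxybenzyl)oxy]ethyl}-3-methyloxiran-2-yl]-6-methylocta-2,5-dien-4-yl 2-(bromomethyl)prop-2-enoate
Conditions: N,N'-diisopropylcarbodiimide, DMAP (cat.), CH2Cl2, −20 to 0 °C
Reagents that add atoms: none
Why: Steglich esterification acylates O6 with retention at C6; low temperature and catalytic DMAP limit attack on the allylic bromide.

Step 13
Reactants: 20 bromomethylacrylate ester
Product: 21 (1Z,3S)-1-[(2R)-4-(bromomethyl)-5-oxo-2,5-dihydrofuran-2-yl]-4-[(2R,3R)-3-{2-[(4-methoxybenzyl)oxy]ethyl}-3-methyloxiran-2-yl]-2-methylbut-1-en-3-yl acetate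
Conditions: Grubbs second-generation catalyst (10 mol%), CH2Cl2 (5 mM), 40 °C
Reagents that add atoms: none
Why: Ring-closing metathesis: the ruthenium carbene forms at the propenyl group (propene is lost) and closes onto the acrylate to give the five-membered lactone ring O–C6–C7=C11–C12 with the allylic bromide in place; the hindered C4=C5 alkene has no productive ring-closing pathway and C6 is untouched (its descriptor becomes R by priority change only).

Step 14
Reactants: 21 PMB-protected bromomethylbutenolide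
Product: 22 (1Z,3S)-1-[(2R)-4-(bromomethyl)-5-oxo-2,5-dihydrofuran-2-yl]-4-[(2R,3R)-3-(2-hydroxyethyl)-3-methyloxiran-2-yl]-2-methylbut-1-en-3-yl acetate
Conditions: DDQ, CH2Cl2/pH 7 buffer, 0 °C
Reagents that add atoms: none
Why: Oxidative cleavage of the PMB ether under buffered neutral conditions, to which the allylic bromide, butenolide, acetate and epoxide should be inert.

Step 15
Reactants: 22 primary alcohol
Product: 23 (1Z,3S)-1-[(2R)-4-(bromomethyl)-5-oxo-2,5-dihydrofuran-2-yl]-2-methyl-4-[(2R,3R)-3-methyl-3-(2-oxoethyl)oxiran-2-yl]but-1-en-3-yl acetate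
Conditions: Dess–Martin periodinane, NaHCO3, CH2Cl2, 0 °C; used at once
Reagents that add atoms: none
Why: Base-free Dess–Martin oxidation gives the β,γ-epoxy aldehyde without the E1cB opening of the epoxide that amine-based oxidations would risk.

Step 16
Reactants: 23 bromomethylbutenolide aldehyde
Product: 25 (1R,3S,4Z,6R,7R,8S,10R)-3-acetoxy-1,10-epoxy-8-hydroxygermacra-4,11(13)-dien-12,6-olide, via allylchromium(III) dichloride 24 (not isolated)
Conditions: CrCl2 (10 equiv), THF, rt, slow addition of 23 (final 2 mM)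
Reagents that add atoms: none
Why: Two equivalents of chromium(II) reduce the allylic C13–Br bond to an η1-allylchromium(III) species whose metal binds the C8 aldehyde oxygen, and the C–C bond then forms at the γ-carbon C7 through a six-membered chair transition state (SE2'), moving the double bond from C7=C11 to the exocyclic C11=C13 position. This is a Nozaki–Hiyama (chromium Barbier) allylation, a reaction type known intermolecularly for 3-(bromomethyl)butenolides and intramolecularly for medium-ring and macrocyclic terpenoid lactones. The ten-membered carbocycle C1–C10 is closed by the C7–C8 bond in a mode that is exo with respect to both the carbonyl group and the allyl unit, the lactone and oxirane rings being already present. C7 is set by attack on the butenolide face anti to the C6 side chain, which gives the trans lactone fusion, and C8 by the chair transition state, in which the butenolide holds C6 trans to C13 (an E-type allyl unit) and C9 sits equatorial, giving the 7,8-anti (7R,8S) arrangement. The step needs cyclisation in preference to oligomerisation, γ- in preference to α-attack, and survival of the β,γ-epoxy aldehyde; slow addition at high dilution, the closed transition state of allylchromium reagents, the neutral and weakly Lewis acidic medium, and the conformational restriction by the Z-alkene and the trans-epoxide should secure these.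

Step 17
Reactants: 25 C8 alcohol
Product: 26 (1R,3S,4Z,6R,7R,8S,10R)-3-acetoxy-1,10-epoxy-8-(3-methylbutanoyloxy)germacra-4,11(13)-dien-12,6-olide (CNP0157657.1)
Conditions: 3-methylbutanoyl chloride, pyridine, DMAP (cat.), CH2Cl2, 0 °C
Reagents that add atoms: 3-methylbutanoyl chloride, CC(C)CC(Cl)=O
Why: DMAP-catalysed acylation of the C8 secondary alcohol with retention; the fast acid chloride at low temperature should outrun translactonisation to the 8,12-olide.

Compound list
1 | (E)-but-2-enal (crotonaldehyde) | C/C=C/C=O | starting material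
2 | propyne | CC#C | starting material
3 | (2E,4S)-hept-2-en-5-yn-4-ol | C/C=C/[C@H](O)C#CC | intermediate
4 | cyclic sodium alkenylaluminate from trans-hydroalumination of 3 (Al on C4, O6 bound to Al) | C/C=C/[C@@H]1O[Al-](OCCOC)(OCCOC)C(C)=C1.[Na+] | intermediate
5 | (2E,4S,5Z)-6-iodohepta-2,5-dien-4-ol | C/C=C/[C@H](O)/C=C(/C)I | intermediate
6 | triethyl{[(2E,4S,5Z)-6-iodohepta-2,5-dien-4-yl]oxy}silane | C/C=C/[C@H](O[Si](CC)(CC)CC)/C=C(/C)I | intermediate
7 | 1-[(but-3-yn-1-yloxy)methyl]-4-methoxybenzene | C#CCCOCc1ccc(OC)cc1 | starting material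
8 | oxirane | C1CO1 | starting material
9 | (E)-{4-[(4-methoxybenzyl)oxy]-2-methylbut-1-en-1-yl}dimethylalane | C[Al](C)/C=C(\C)CCOCc1ccc(OC)cc1 | intermediate
10 | lithium butyl{(E)-4-[(4-methoxybenzyl)oxy]-2-methylbut-1-en-1-yl}dimethylaluminate | [Li+].CCCC[Al-](C)(C)/C=C(\C)CCOCc1ccc(OC)cc1 | intermediate
11 | (E)-6-[(4-methoxybenzyl)oxy]-4-methylhex-3-en-1-ol | OCC/C=C(\C)CCOCc1ccc(OC)cc1 | intermediate
12 | (E)-6-[(4-methoxybenzyl)oxy]-4-methylhex-3-enal | O=CC/C=C(\C)CCOCc1ccc(OC)cc1 | intermediate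
13 | (2E,4S,5Z,9E)-12-[(4-methoxybenzyl)oxy]-6,10-dimethyl-4-[(triethylsilyl)oxy]dodeca-2,5,9-trien-7-ol, C7-epimer mixture | C/C=C/[C@H](O[Si](CC)(CC)CC)/C=C(/C)C(O)C/C=C(\C)CCOCc1ccc(OC)cc1 | intermediate
14 | (2E,4S,5Z,9E)-12-[(4-methoxybenzyl)oxy]-6,10-dimethyl-4-[(triethylsilyl)oxy]dodeca-2,5,9-trien-7-one | C/C=C/[C@H](O[Si](CC)(CC)CC)/C=C(/C)C(=O)C/C=C(\C)CCOCc1ccc(OC)cc1 | intermediate
15 | (2E,4S,5Z,7S,9E)-12-[(4-methoxybenzyl)oxy]-6,10-dimethyl-4-[(triethylsilyl)oxy]dodeca-2,5,9-trien-7-ol | C/C=C/[C@H](O[Si](CC)(CC)CC)/C=C(/C)[C@@H](O)C/C=C(\C)CCOCc1ccc(OC)cc1 | intermediate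
16 | (2E,4S,5Z,7S,9E)-12-[(4-methoxybenzyl)oxy]-6,10-dimethyl-4-[(triethylsilyl)oxy]dodeca-2,5,9-trien-7-yl acetate | C/C=C/[C@H](O[Si](CC)(CC)CC)/C=C(/C)[C@@H](OC(C)=O)C/C=C(\C)CCOCc1ccc(OC)cc1 | intermediate
17 | (2E,4S,5Z,7S)-8-[(2R,3R)-3-{2-[(4-methoxybenzyl)oxy]ethyl}-3-methyloxiran-2-yl]-6-methyl-4-[(triethylsilyl)oxy]octa-2,5-dien-7-yl acetate | C/C=C/[C@H](O[Si](CC)(CC)CC)/C=C(/C)[C@@H](OC(C)=O)C[C@H]1O[C@]1(C)CCOCc1ccc(OC)cc1 | intermediate
18 | (2E,4S,5Z,7S)-4-hydroxy-8-[(2R,3R)-3-{2-[(4-methoxybenzyl)oxy]ethyl}-3-methyloxiran-2-yl]-6-methylocta-2,5-dien-7-yl acetate | C/C=C/[C@H](O)/C=C(/C)[C@@H](OC(C)=O)C[C@H]1O[C@]1(C)CCOCc1ccc(OC)cc1 | intermediate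
19 | 2-(bromomethyl)prop-2-enoic acid | C=C(CBr)C(=O)O | starting material
20 | (2E,4S,5Z,7S)-7-acetoxy-8-[(2R,3R)-3-{2-[(4-methoxybenzyl)oxy]ethyl}-3-methyloxiran-2-yl]-6-methylocta-2,5-dien-4-yl 2-(bromomethyl)prop-2-enoate | C/C=C/[C@H](OC(=O)C(=C)CBr)/C=C(/C)[C@@H](OC(C)=O)C[C@H]1O[C@]1(C)CCOCc1ccc(OC)cc1 | intermediate
21 | (1Z,3S)-1-[(2R)-4-(bromomethyl)-5-oxo-2,5-dihydrofuran-2-yl]-4-[(2R,3R)-3-{2-[(4-methoxybenzyl)oxy]ethyl}-3-methyloxiran-2-yl]-2-methylbut-1-en-3-yl acetate | BrCC1=C[C@H](OC1=O)/C=C(/C)[C@@H](OC(C)=O)C[C@H]2O[C@]2(C)CCOCc2ccc(OC)cc2 | intermediate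
22 | (1Z,3S)-1-[(2R)-4-(bromomethyl)-5-oxo-2,5-dihydrofuran-2-yl]-4-[(2R,3R)-3-(2-hydroxyethyl)-3-methyloxiran-2-yl]-2-methylbut-1-en-3-yl acetate | BrCC1=C[C@H](OC1=O)/C=C(/C)[C@@H](OC(C)=O)C[C@H]2O[C@]2(C)CCO | intermediate
23 | (1Z,3S)-1-[(2R)-4-(bromomethyl)-5-oxo-2,5-dihydrofuran-2-yl]-2-methyl-4-[(2R,3R)-3-methyl-3-(2-oxoethyl)oxiran-2-yl]but-1-en-3-yl acetate | BrCC1=C[C@H](OC1=O)/C=C(/C)[C@@H](OC(C)=O)C[C@H]2O[C@]2(C)CC=O | intermediate
24 | allylchromium(III) dichloride derived from 23 (chromium on C13) | Cl[Cr](Cl)CC1=C[C@H](OC1=O)/C=C(/C)[C@@H](OC(C)=O)C[C@H]2O[C@]2(C)CC=O | intermediate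
25 | (1R,3S,4Z,6R,7R,8S,10R)-3-acetoxy-1,10-epoxy-8-hydroxygermacra-4,11(13)-dien-12,6-olide | C=C1C(=O)O[C@@H]2/C=C(/C)[C@@H](OC(C)=O)C[C@H]3O[C@]3(C)C[C@H](O)[C@@H]12 | intermediate
26 | (1R,3S,4Z,6R,7R,8S,10R)-3-acetoxy-1,10-epoxy-8-(3-methylbutanoyloxy)germacra-4,11(13)-dien-12,6-olide (CNP0157657.1) | C=C1C(=O)O[C@@H]2/C=C(/C)[C@@H](OC(C)=O)C[C@H]3O[C@]3(C)C[C@H](OC(=O)CC(C)C)[C@@H]12 | target

Total step count: 17. Longest linear sequence: 15 steps (steps 1–3 and 6–17, from crotonaldehyde).

Steps most likely to fail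

Step 16. The slow macrocyclisation may lose to intermolecular allylation. The aldehyde may add to the butenolide face syn to the C6 chain or through a boat transition state, giving the cis-fused lactone or the C8 epimer. The β,γ-epoxy aldehyde may also open by β-elimination or by chromium(III)-assisted transannular attack. The fallback replaces the reductive metal by a preformed allylboron reagent and sets out from 22. Palladium-catalysed borylation of the allylic bromide (B2pin2, Pd2(dba)3, DMSO, rt) should give the pinacol allylboronate alcohol F1. Buffered Dess–Martin oxidation should then give the allylboronate aldehyde F2. Heating F2 in dilute toluene (2 mM, 80 °C) should close the ring by uncatalysed allylboration through the same chair arrangement, with no Lewis acid or reductant present. Hydrolysis of the borate during aqueous work-up returns to the route at 25.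

Step 10. The dioxirane may also oxidise C4=C5 or the propenyl group, facial control on the chiral substrate may be incomplete, and the acetate may hydrolyse at the buffer pH. The fallback moves the epoxidation to the one-alkene stage and sets out from 11. Shi epoxidation of 11 should give the epoxy alcohol F3, and buffered Dess–Martin oxidation the epoxy aldehyde F4. Nozaki–Hiyama–Kishi coupling of F4 with 6 should give the epoxy allylic alcohol F5 as a C3-epimer mixture. Dess–Martin oxidation then gives the epoxy enone F6, and reduction with the (R)-CBS catalyst and catecholborane the (3S)-epoxy alcohol F7. Acetylation as in step 9 returns to the route at 17.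

Step 8. The α-methyl Z-enone may isomerise to the E isomer during oxidation or reduction, or hydride delivery may be poorly face-selective. The fallback avoids the ketone and sets out from 13. The C3 epimers of 13 are separated by chromatography. The 3S epimer is 15 and is acetylated as in step 9. The (3R)-alcohol F8 is converted by Mitsunobu inversion with acetic acid (PPh3, DIAD, THF, 0 °C) directly into the 3S acetate. Both streams rejoin the route at 16.

Further compounds
F1 | step 16 | (1Z,3S)-4-[(2R,3R)-3-(2-hydroxyethyl)-3-methyloxiran-2-yl]-2-methyl-1-{(2R)-5-oxo-4-[(4,4,5,5-tetramethyl-1,3,2-dioxaborolan-2-yl)methyl]-2,5-dihydrofuran-2-yl}but-1-en-3-yl acetate | CC1(C)OB(CC2=C[C@H](OC2=O)/C=C(/C)[C@@H](OC(C)=O)C[C@H]3O[C@]3(C)CCO)OC1(C)C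
F2 | step 16 | (1Z,3S)-2-methyl-4-[(2R,3R)-3-methyl-3-(2-oxoethyl)oxiran-2-yl]-1-{(2R)-5-oxo-4-[(4,4,5,5-tetramethyl-1,3,2-dioxaborolan-2-yl)methyl]-2,5-dihydrofuran-2-yl}but-1-en-3-yl acetate | CC1(C)OB(CC2=C[C@H](OC2=O)/C=C(/C)[C@@H](OC(C)=O)C[C@H]3O[C@]3(C)CC=O)OC1(C)C
F3 | step 10 | 2-[(2R,3R)-3-{2-[(4-methoxybenzyl)oxy]ethyl}-3-methyloxiran-2-yl]ethan-1-ol | OCC[C@H]1O[C@]1(C)CCOCc1ccc(OC)cc1
F4 | step 10 | 2-[(2R,3R)-3-{2-[(4-methoxybenzyl)oxy]ethyl}-3-methyloxiran-2-yl]acetaldehyde | O=CC[C@H]1O[C@]1(C)CCOCc1ccc(OC)cc1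
F5 | step 10 | (2E,4S,5Z)-8-[(2R,3R)-3-{2-[(4-methoxybenzyl)oxy]ethyl}-3-methyloxiran-2-yl]-6-methyl-4-[(triethylsilyl)oxy]octa-2,5-dien-7-ol, C7-epimer mixture | C/C=C/[C@H](O[Si](CC)(CC)CC)/C=C(/C)C(O)C[C@H]1O[C@]1(C)CCOCc1ccc(OC)cc1
F6 | step 10 | (2E,4S,5Z)-8-[(2R,3R)-3-{2-[(4-methoxybenzyl)oxy]ethyl}-3-methyloxiran-2-yl]-6-methyl-4-[(triethylsilyl)oxy]octa-2,5-dien-7-one | C/C=C/[C@H](O[Si](CC)(CC)CC)/C=C(/C)C(=O)C[C@H]1O[C@]1(C)CCOCc1ccc(OC)cc1
F7 | step 10 | (2E,4S,5Z,7S)-8-[(2R,3R)-3-{2-[(4-methoxybenzyl)oxy]ethyl}-3-methyloxiran-2-yl]-6-methyl-4-[(triethylsilyl)oxy]octa-2,5-dien-7-ol | C/C=C/[C@H](O[Si](CC)(CC)CC)/C=C(/C)[C@@H](O)C[C@H]1O[C@]1(C)CCOCc1ccc(OC)cc1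
F8 | step 8 | (2E,4S,5Z,7R,9E)-12-[(4-methoxybenzyl)oxy]-6,10-dimethyl-4-[(triethylsilyl)oxy]dodeca-2,5,9-trien-7-ol | C/C=C/[C@H](O[Si](CC)(CC)CC)/C=C(/C)[C@H](O)C/C=C(\C)CCOCc1ccc(OC)cc1
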